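**Plan**

1. Numbering follows the target SMILES: C1 (CH‑iPr), C2 and C6 (ring‑fusion CH), C3, C4 (C‑CH3) and C5 complete the five‑membered ring (C4–C5 epoxide); C7, C8 (C(CH3)OH), C9 and C10 (CH–O‑acyl) complete the seven‑membered ring. β is the face of H‑2, the isopropyl group, C5 on C6, the C8 hydroxyl and the epoxide oxygen; TBS = tert‑butyldimethylsilyl.
2. Retrosynthesis: cut the aryl ester at C10–O and the epoxide oxygen, open the cyclopentene at C4=C5 (ring‑closing metathesis), trace the C8 methyl carbinol back to a C7=C8 enoate and C10–O/C1–H back to a silyl enol ether. Then cut C2–C6 (Cope shift) and C8–C9/C8–C10 (cyclopropanation), which leaves siloxydiene 8 and vinyldiazoacetate 13.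
3. Enabling feature: in the seven‑membered ring the fusion bond C2–C6 lies opposite C9, and the two carbons flanking C9 (C8 and C10) are the oxygenated ones. A cyclopropane on C8–C9–C10 carrying the alkenyl arms C7=C6 and C1=C2 therefore rearranges to exactly this ring, with C8 arriving as the ester‑bearing carbene carbon and C10 as an enol ether carbon.
4. Forward: two fragments (6 and 2 steps) → seven‑membered ring with C2 and C6 (step 9) → C8 carbinol → C10 ketone, C1, C10 alcohol, ester → five‑membered ring by metathesis → epoxide → free phenol.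
5. Stereochemistry: C2/C6 (trans) from the chiral dirhodium catalyst together with the E and Z alkene geometries; C8 from the Sharpless reagent; C1 by equilibration; C10 by reduction directed from the C8 hydroxyl; C4/C5 by epoxidation directed from the same hydroxyl.

Key step: step 9

Assumption: 1, 3, 9, 10 and 23 are purchased; the absolute sense of step 9 (R ligand gives the series drawn) and of step 11 (D‑(−)‑tartrate gives the β epoxide) is taken from the established empirical models for these reagents, and the mirror‑image ligand would be used if either assignment proved reversed on this substrate.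

**Route**

Step 1
Reactants: 1 methyl bis(2,2,2‑trifluoroethyl)phosphonoacetate
Product: 2 methyl 2‑[bis(2,2,2‑trifluoroethoxy)phosphoryl]‑3‑methylbutanoate (racemic)
Conditions: NaH, DMF, 0 °C; then 2‑iodopropane, 50 °C
Reagents that add atoms: 2‑iodopropane, CC(C)I
Why: C‑alkylation of the stabilised phosphonoacetate anion (enolate alkylation) is the standard access to α‑substituted olefination reagents, and the new α‑carbon is racemic and becomes an sp2 centre in step 3.

Step 2
Reactants: 3 ethyl (2‑methyl‑1,3‑dioxolan‑2‑yl)acetate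
Product: 4 (2‑methyl‑1,3‑dioxolan‑2‑yl)acetaldehyde
Conditions: iBu2AlH (1.05 equiv), CH2Cl2, −78 °C; Rochelle salt work‑up
Reagents that add atoms: none
Why: Partial ester reduction with one equivalent of iBu2AlH at low temperature stops at the aluminium hemiacetal, which gives the aldehyde on work‑up while the ketal is inert.

Step 3
Reactants: 2 methyl 2‑[bis(2,2,2‑trifluoroethoxy)phosphoryl]‑3‑methylbutanoate; 4 (2‑methyl‑1,3‑dioxolan‑2‑yl)acetaldehyde
Product: 5 methyl (Z)‑2‑isopropyl‑4‑(2‑methyl‑1,3‑dioxolan‑2‑yl)but‑2‑enoate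
Conditions: KN(SiMe3)2, 18‑crown‑6, THF, −78 °C
Reagents that add atoms: none
Why: In this Still–Gennari olefination the electron‑poor trifluoroethyl phosphonate eliminates fast from the kinetic adduct, so the trisubstituted enoate should form with the ester cis to the aldehyde‑derived CH2 group, the geometry needed later for the Z arm.

Step 4
Reactants: 5 methyl (Z)‑2‑isopropyl‑4‑(2‑methyl‑1,3‑dioxolan‑2‑yl)but‑2‑enoate
Product: 6 (Z)‑N‑methoxy‑N‑methyl‑2‑isopropyl‑4‑(2‑methyl‑1,3‑dioxolan‑2‑yl)but‑2‑enamide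
Conditions: MeNH(OMe)·HCl, iPrMgCl, THF, −20 → 0 °C
Reagents that add atoms: N,O‑dimethylhydroxylamine hydrochloride, CNOC.Cl
Why: Aminolysis of the ester by the magnesium amide of N,O‑dimethylhydroxylamine (Weinreb amide formation) is direct and should not isomerise the hindered Z alkene.

Step 5
Reactants: 6 (Z)‑N‑methoxy‑N‑methyl‑2‑isopropyl‑4‑(2‑methyl‑1,3‑dioxolan‑2‑yl)but‑2‑enamide
Product: 7 (Z)‑3‑isopropyl‑5‑(2‑methyl‑1,3‑dioxolan‑2‑yl)pent‑3‑en‑2‑one
Conditions: MeMgBr, THF, −20 → 0 °C
Reagents that add atoms: methylmagnesium bromide, C[Mg]Br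
Why: Grignard addition to a Weinreb amide stops at the chelated tetrahedral intermediate and releases the methyl ketone only on work‑up (Weinreb ketone synthesis).

Step 6
Reactants: 7 (Z)‑3‑isopropyl‑5‑(2‑methyl‑1,3‑dioxolan‑2‑yl)pent‑3‑en‑2‑one
Product: 8 (Z)‑2‑(tert‑butyldimethylsilyloxy)‑3‑isopropyl‑5‑(2‑methyl‑1,3‑dioxolan‑2‑yl)penta‑1,3‑diene
Conditions: LiN(iPr)2, THF, −78 °C; then tBuMe2SiOTf
Reagents that add atoms: tert‑butyldimethylsilyl trifluoromethanesulfonate, CC(C)(C)[Si](C)(C)OS(=O)(=O)C(F)(F)F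
Why: Kinetic deprotonation of the methyl group and O‑silylation (kinetic silyl enol ether formation) should give the cross‑conjugated 2‑silyloxydiene without touching the γ‑hydrogens or the Z alkene.

Step 7
Reactants: 9 3‑(tert‑butyldimethylsilyloxy)propanal; 10 ethyl diazoacetate
Product: 11 ethyl 5‑(tert‑butyldimethylsilyloxy)‑2‑diazo‑3‑hydroxypentanoate (racemic)
Conditions: DBU (10 mol%), MeCN, rt
Reagents that add atoms: none
Why: Base‑catalysed aldol‑type addition of the diazoacetate carbon to an aldehyde is a mild known route to α‑diazo‑β‑hydroxy esters, and the racemic carbinol centre disappears in step 8.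

Step 8
Reactants: 11 ethyl 5‑(tert‑butyldimethylsilyloxy)‑2‑diazo‑3‑hydroxypentanoate
Product: 13 ethyl (E)‑5‑(tert‑butyldimethylsilyloxy)‑2‑diazopent‑3‑enoate, via O‑trifluoroacetate 12 (not isolated)
Conditions: (CF3CO)2O, Et3N, CH2Cl2, 0 °C
Reagents that add atoms: none
Why: Acylation of the hydroxyl and amine‑induced elimination toward the neighbouring CH2 (dehydration) is the standard way to 4‑substituted vinyldiazoacetates and should give the conjugated E alkene.

Step 9
Reactants: 8 (Z)‑2‑(tert‑butyldimethylsilyloxy)‑3‑isopropyl‑5‑(2‑methyl‑1,3‑dioxolan‑2‑yl)penta‑1,3‑diene; 13 ethyl (E)‑5‑(tert‑butyldimethylsilyloxy)‑2‑diazopent‑3‑enoate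
Product: 15 ethyl 10‑(TBS‑oxy)‑1‑isopropyl‑2α‑[(2‑methyl‑1,3‑dioxolan‑2‑yl)methyl]‑6β‑[(TBS‑oxy)methyl]cyclohepta‑1(10),7‑diene‑8‑carboxylate (target numbering), via cis‑divinylcyclopropane 14 (not isolated)
Conditions: Rh2(R‑DOSP)4 [dirhodium tetrakis((R)‑N‑(4‑dodecylbenzenesulfonyl)prolinate)] (1 mol%), hexanes, −40 °C, slow addition of 13; then toluene, 100 °C
Reagents that add atoms: none
Why: The catalyst converts 13 into a donor/acceptor vinylcarbene of divalent rhodium that adds to the terminal C9=C10 enol ether double bond of 8 in one asynchronous step (bonds C8–C9 and C8–C10), giving 14 with the two alkenyl groups cis, and heating then drives the (3,3) sigmatropic Cope shift that breaks C8–C10 and forms C2–C6. The closest known reaction type is the tandem cyclopropanation/Cope rearrangement (formal (4+3) cycloaddition) of vinyldiazoacetates with 2‑silyloxydienes under chiral dirhodium tetracarboxylate catalysis. The seven‑membered ring closes by bonding of the two alkene termini C2 and C6 across the cyclopropane in a boat transition state, that is by a four‑carbon ring expansion of the three‑membered ring with release of its strain. C8 and C10 of 14 are set by the chiral prolinate ligands, which select the carbene face, and by the preference of the carbene's vinyl group to end cis to the π substituent of the alkene; the stereospecific boat shift passes this on to C6, whose E‑placed CH2OTBS group ends on the same face as the hydrogen of C2, and to C2, whose Z‑placed side chain ends on the other face, so that C2 and C6 are trans and of one absolute sense. The step needs attack at the 1,1‑disubstituted enol ether alkene only, which its electron richness and the inertness of trisubstituted alkenes and of the substituted vinyl terminus toward such carbenes should secure, and it needs the Z geometry of 8 to be kept, for which the price is the higher temperature that an inward‑pointing Z substituent imposes on the boat.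

Step 10
Reactants: 15 ethyl 10‑(TBS‑oxy)‑1‑isopropyl‑2α‑[(2‑methyl‑1,3‑dioxolan‑2‑yl)methyl]‑6β‑[(TBS‑oxy)methyl]cyclohepta‑1(10),7‑diene‑8‑carboxylate
Product: 16 [10‑(TBS‑oxy)‑1‑isopropyl‑2α‑[(2‑methyl‑1,3‑dioxolan‑2‑yl)methyl]‑6β‑[(TBS‑oxy)methyl]cyclohepta‑1(10),7‑dien‑8‑yl]methanol
Conditions: iBu2AlH (2.2 equiv), CH2Cl2, −78 °C
Reagents that add atoms: none
Why: 1,2‑Reduction of the conjugated ester by iBu2AlH gives the primary allylic alcohol, while silyl enol ether, silyl ether and ketal are inert to the hydride.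

Step 11
Reactants: 16 [10‑(TBS‑oxy)‑1‑isopropyl‑2α‑[(2‑methyl‑1,3‑dioxolan‑2‑yl)methyl]‑6β‑[(TBS‑oxy)methyl]cyclohepta‑1(10),7‑dien‑8‑yl]methanol
Product: 17 [7β,8β‑epoxy‑10‑(TBS‑oxy)‑1‑isopropyl‑2α‑[(2‑methyl‑1,3‑dioxolan‑2‑yl)methyl]‑6β‑[(TBS‑oxy)methyl]cyclohept‑1(10)‑en‑8‑yl]methanol (epoxide oxygen β; CH2OH α)
Conditions: Ti(OiPr)4 (10 mol%), D‑(−)‑diisopropyl tartrate (12 mol%), tBuOOH, 4 Å molecular sieves, CH2Cl2, −20 °C
Reagents that add atoms: tert‑butyl hydroperoxide, CC(C)(C)OO
Why: In this Sharpless asymmetric epoxidation the allylic alkoxide binds the titanium tartrate, which should deliver oxygen to the β face of C7=C8 under reagent control (setting C7 and C8, on the side of the C6 side chain), while the non‑coordinating silyl enol ether is left alone.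

Step 12
Reactants: 17 the 7β,8β‑epoxy alcohol
Product: 18 methanesulfonate of 17 (8α‑CH2OSO2CH3)
Conditions: MsCl, Et3N, CH2Cl2, 0 °C
Reagents that add atoms: methanesulfonyl chloride, CS(=O)(=O)Cl
Why: Sulfonylation of the primary alcohol (mesylate formation) under amine base turns CH2OH into a leaving group without affecting epoxide or enol ether.

Step 13
Reactants: 18 the epoxy mesylate
Product: 19 10‑(TBS‑oxy)‑1‑isopropyl‑8α‑methyl‑2α‑[(2‑methyl‑1,3‑dioxolan‑2‑yl)methyl]‑6β‑[(TBS‑oxy)methyl]cyclohept‑1(10)‑en‑8β‑ol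
Conditions: LiEt3BH (3 equiv), THF, 0 °C → rt
Reagents that add atoms: none
Why: Hydride reduction with LiEt3BH displaces the primary mesylate (giving the C8 methyl) and opens the trisubstituted epoxide by SN2 attack at the less substituted C7, so the C8–O bond and its β configuration are retained in the tertiary alcohol.

Step 14
Reactants: 19 the tertiary alcohol with the intact silyl enol ether
Product: 21 8β‑hydroxy‑1β‑isopropyl‑8α‑methyl‑2α‑[(2‑methyl‑1,3‑dioxolan‑2‑yl)methyl]‑6β‑[(TBS‑oxy)methyl]cycloheptan‑10‑one, via 1α‑isopropyl ketone 20 (not isolated)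
Conditions: K2CO3, MeOH, rt
Reagents that add atoms: none
Why: Basic methanolysis cleaves the enol silyl ether but not the alkyl silyl ether (an enolate leaves about as readily as a phenoxide), and the same base should equilibrate C1 through the enolate (thermodynamic epimerisation) to the isomer with the isopropyl group trans to the C2 side chain.

Step 15
Reactants: 21 the β‑hydroxy ketone
Product: 22 1β‑isopropyl‑8α‑methyl‑2α‑[(2‑methyl‑1,3‑dioxolan‑2‑yl)methyl]‑6β‑[(TBS‑oxy)methyl]cycloheptane‑8β,10α‑diol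
Conditions: Me4NBH(OAc)3, MeCN/AcOH, −20 °C → rt
Reagents that add atoms: none
Why: In this Evans–Saksena reduction the C8 hydroxyl exchanges onto boron and delivers hydride intramolecularly to the β face of the C10 ketone, which should give the 1,3‑anti diol and thus the α hydroxyl at C10, trans to the isopropyl group.

Step 16
Reactants: 22 the 8β,10α‑diol; 23 4‑(benzyloxy)benzoyl chloride
Product: 24 8β‑hydroxy‑1β‑isopropyl‑8α‑methyl‑2α‑[(2‑methyl‑1,3‑dioxolan‑2‑yl)methyl]‑6β‑[(TBS‑oxy)methyl]cycloheptan‑10α‑yl 4‑(benzyloxy)benzoate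
Conditions: Et3N, DMAP (10 mol%), CH2Cl2, rt
Reagents that add atoms: none
Why: DMAP‑catalysed acylation with an acid chloride (nucleophilic catalysis) esterifies the secondary C10 hydroxyl, and the tertiary C8 hydroxyl does not react under these conditions.

Step 17
Reactants: 24 the protected ester
Product: 25 8β‑hydroxy‑6β‑(hydroxymethyl)‑1β‑isopropyl‑8α‑methyl‑2α‑(2‑oxopropyl)cycloheptan‑10α‑yl 4‑(benzyloxy)benzoate
Conditions: 1 M HCl (aq), THF, rt
Reagents that add atoms: water, O
Why: Dilute aqueous acid removes the primary silyl ether and the dioxolane in one operation (desilylation and acetal hydrolysis), while the aryl benzyl ether, the ester and the tertiary alcohol tolerate it.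

Step 18
Reactants: 25 the hydroxy ketone
Product: 26 6β‑formyl‑8β‑hydroxy‑1β‑isopropyl‑8α‑methyl‑2α‑(2‑oxopropyl)cycloheptan‑10α‑yl 4‑(benzyloxy)benzoate
Conditions: Dess–Martin periodinane, pyridine, CH2Cl2, 0 °C
Reagents that add atoms: none
Why: Dess–Martin oxidation converts the primary alcohol to the aldehyde under buffered, nearly neutral conditions that should avoid epimerisation at C6 and aldol reaction with the methyl ketone, and the tertiary alcohol cannot be oxidised.

Step 19
Reactants: 26 the keto aldehyde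
Product: 27 6β‑ethenyl‑8β‑hydroxy‑1β‑isopropyl‑8α‑methyl‑2α‑(2‑methylprop‑2‑enyl)cycloheptan‑10α‑yl 4‑(benzyloxy)benzoate
Conditions: Ph3PCH3Br, KN(SiMe3)2, THF, 0 °C; then 26, −78 → 0 °C (excess ylide)
Reagents that add atoms: methyltriphenylphosphonium bromide, C[P+](c1ccccc1)(c1ccccc1)c1ccccc1.[Br-]
Why: Double Wittig methylenation with the unstabilised ylide converts aldehyde and methyl ketone into vinyl and isopropenyl groups, the aldehyde reacting first and fast at low temperature, which limits enolisation at C6, and the ester is not attacked.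

Step 20
Reactants: 27 the 1,6‑diene
Product: 28 trans‑fused bicyclo[5.3.0]dec‑4‑ene (target numbering: C4=C5 with 4‑methyl; H‑2 β; H‑6 α; 1β‑isopropyl; 8α‑methyl; 8β‑hydroxy) 10α‑yl 4‑(benzyloxy)benzoate
Conditions: second‑generation Grubbs catalyst RuCl2(=CHPh)(H2IMes)(PCy3) (5 mol%), CH2Cl2, 40 °C
Reagents that add atoms: none
Why: Ring‑closing metathesis of a monosubstituted with a 1,1‑disubstituted alkene closes the five‑membered ring at C4=C5 with loss of ethene, the trans ring fusion being fixed already by C2 and C6.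

Step 21
Reactants: 28 the cyclopentene
Product: 29 4β,5β‑epoxide of 28 (4α‑methyl; otherwise as 28)
Conditions: VO(acac)2 (5 mol%), tBuOOH, CH2Cl2, 0 °C → rt
Reagents that add atoms: tert‑butyl hydroperoxide, CC(C)(C)OO
Why: In this hydroxyl‑directed epoxidation the vanadate ester of the β C8 hydroxyl should deliver the peroxide oxygen to the β face of C4=C5, setting C4 and C5 syn to the C8 oxygen, and that hydroxyl cannot open a syn epoxide from the rear.

Step 22
Reactants: 29 the benzyl‑protected epoxide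
Product: 30 CNP0245441.1 (4β,5β‑epoxy‑8β‑hydroxy‑1β‑isopropyl‑4α,8α‑dimethyl trans‑fused bicyclo[5.3.0]decan‑10α‑yl 4‑hydroxybenzoate)
Conditions: H2 (1 atm), Pd/C, EtOAc, rt
Reagents that add atoms: none
Why: Hydrogenolysis of the aryl benzyl ether over palladium frees the phenol under neutral conditions that the non‑benzylic epoxide, the ester and the tertiary alcohol should survive.

**Compound list**

1 | methyl bis(2,2,2‑trifluoroethyl)phosphonoacetate | COC(=O)CP(=O)(OCC(F)(F)F)OCC(F)(F)F | starting material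
2 | methyl 2‑[bis(2,2,2‑trifluoroethoxy)phosphoryl]‑3‑methylbutanoate (racemic) | COC(=O)C(C(C)C)P(=O)(OCC(F)(F)F)OCC(F)(F)F | intermediate
3 | ethyl (2‑methyl‑1,3‑dioxolan‑2‑yl)acetate | CCOC(=O)CC1(C)OCCO1 | starting material
4 | (2‑methyl‑1,3‑dioxolan‑2‑yl)acetaldehyde | O=CCC1(C)OCCO1 | intermediate
5 | methyl (Z)‑2‑isopropyl‑4‑(2‑methyl‑1,3‑dioxolan‑2‑yl)but‑2‑enoate | COC(=O)/C(C(C)C)=C\CC1(C)OCCO1 | intermediate
6 | (Z)‑N‑methoxy‑N‑methyl‑2‑isopropyl‑4‑(2‑methyl‑1,3‑dioxolan‑2‑yl)but‑2‑enamide | CON(C)C(=O)/C(C(C)C)=C\CC1(C)OCCO1 | intermediate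
7 | (Z)‑3‑isopropyl‑5‑(2‑methyl‑1,3‑dioxolan‑2‑yl)pent‑3‑en‑2‑one | CC(=O)/C(C(C)C)=C\CC1(C)OCCO1 | intermediate
8 | (Z)‑2‑(tert‑butyldimethylsilyloxy)‑3‑isopropyl‑5‑(2‑methyl‑1,3‑dioxolan‑2‑yl)penta‑1,3‑diene | C=C(O[Si](C)(C)C(C)(C)C)/C(C(C)C)=C\CC1(C)OCCO1 | intermediate
9 | 3‑(tert‑butyldimethylsilyloxy)propanal | O=CCCO[Si](C)(C)C(C)(C)C | starting material
10 | ethyl diazoacetate | CCOC(=O)C=[N+]=[N-] | starting material
11 | ethyl 5‑(tert‑butyldimethylsilyloxy)‑2‑diazo‑3‑hydroxypentanoate (racemic) | CCOC(=O)C(=[N+]=[N-])C(O)CCO[Si](C)(C)C(C)(C)C | intermediate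
12 | O‑trifluoroacetate of 11 (not isolated) | CCOC(=O)C(=[N+]=[N-])C(OC(=O)C(F)(F)F)CCO[Si](C)(C)C(C)(C)C | intermediate
13 | ethyl (E)‑5‑(tert‑butyldimethylsilyloxy)‑2‑diazopent‑3‑enoate | CCOC(=O)C(=[N+]=[N-])/C=C/CO[Si](C)(C)C(C)(C)C | intermediate
14 | ethyl 2‑(TBS‑oxy)‑1‑[(E)‑3‑(TBS‑oxy)prop‑1‑enyl]‑2‑[(Z)‑2‑methyl‑5‑(2‑methyl‑1,3‑dioxolan‑2‑yl)pent‑3‑en‑3‑yl]cyclopropane‑1‑carboxylate, the two alkenyl groups cis (not isolated) | CCOC(=O)[C@@]1(/C=C/CO[Si](C)(C)C(C)(C)C)C[C@]1(O[Si](C)(C)C(C)(C)C)/C(C(C)C)=C\CC2(C)OCCO2 | intermediate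
15 | ethyl 10‑(TBS‑oxy)‑1‑isopropyl‑2α‑[(2‑methyl‑1,3‑dioxolan‑2‑yl)methyl]‑6β‑[(TBS‑oxy)methyl]cyclohepta‑1(10),7‑diene‑8‑carboxylate | CC(C)C1=C(O[Si](C)(C)C(C)(C)C)CC(C(=O)OCC)=C[C@H](CO[Si](C)(C)C(C)(C)C)[C@H]1CC2(C)OCCO2 | intermediate
16 | allylic alcohol (8‑CH2OH in place of the ester of 15) | CC(C)C1=C(O[Si](C)(C)C(C)(C)C)CC(CO)=C[C@H](CO[Si](C)(C)C(C)(C)C)[C@H]1CC2(C)OCCO2 | intermediate
17 | 7β,8β‑epoxy alcohol (8α‑CH2OH) | CC(C)C1=C(O[Si](C)(C)C(C)(C)C)C[C@]2(CO)O[C@@H]2[C@H](CO[Si](C)(C)C(C)(C)C)[C@H]1CC3(C)OCCO3 | intermediate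
18 | methanesulfonate of 17 | CC(C)C1=C(O[Si](C)(C)C(C)(C)C)C[C@]2(COS(C)(=O)=O)O[C@@H]2[C@H](CO[Si](C)(C)C(C)(C)C)[C@H]1CC3(C)OCCO3 | intermediate
19 | 8β‑hydroxy‑8α‑methyl silyl enol ether | CC(C)C1=C(O[Si](C)(C)C(C)(C)C)C[C@](C)(O)C[C@H](CO[Si](C)(C)C(C)(C)C)[C@H]1CC2(C)OCCO2 | intermediate
20 | 1α‑isopropyl (C1‑epimeric) ketone (not isolated) | CC(C)[C@@H]1[C@H](CC2(C)OCCO2)[C@@H](CO[Si](C)(C)C(C)(C)C)C[C@@](C)(O)CC1=O | intermediate
21 | 8β‑hydroxy‑1β‑isopropyl‑8α‑methyl‑2α‑[(2‑methyl‑1,3‑dioxolan‑2‑yl)methyl]‑6β‑[(TBS‑oxy)methyl]cycloheptan‑10‑one | CC(C)[C@H]1[C@H](CC2(C)OCCO2)[C@@H](CO[Si](C)(C)C(C)(C)C)C[C@@](C)(O)CC1=O | intermediate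
22 | corresponding 8β,10α‑diol | CC(C)[C@H]1[C@H](CC2(C)OCCO2)[C@@H](CO[Si](C)(C)C(C)(C)C)C[C@@](C)(O)C[C@@H]1O | intermediate
23 | 4‑(benzyloxy)benzoyl chloride | O=C(Cl)c1ccc(OCc2ccccc2)cc1 | starting material
24 | 10α‑[4‑(benzyloxy)benzoate] of 22 | CC(C)[C@H]1[C@H](CC2(C)OCCO2)[C@@H](CO[Si](C)(C)C(C)(C)C)C[C@@](C)(O)C[C@@H]1OC(=O)c1ccc(OCc2ccccc2)cc1 | intermediate
25 | 6β‑hydroxymethyl‑2α‑(2‑oxopropyl) ester | CC(C)[C@H]1[C@H](CC(C)=O)[C@@H](CO)C[C@@](C)(O)C[C@@H]1OC(=O)c1ccc(OCc2ccccc2)cc1 | intermediate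
26 | 6β‑formyl‑2α‑(2‑oxopropyl) ester | CC(C)[C@H]1[C@H](CC(C)=O)[C@@H](C=O)C[C@@](C)(O)C[C@@H]1OC(=O)c1ccc(OCc2ccccc2)cc1 | intermediate
27 | 6β‑ethenyl‑2α‑(2‑methylprop‑2‑enyl) ester | CC(C)[C@H]1[C@H](CC(C)=C)[C@@H](C=C)C[C@@](C)(O)C[C@@H]1OC(=O)c1ccc(OCc2ccccc2)cc1 | intermediate
28 | trans‑fused cyclopentene (C4=C5) benzyloxybenzoate | CC(C)[C@H]1[C@@H]2CC(C)=C[C@H]2C[C@@](C)(O)C[C@@H]1OC(=O)c1ccc(OCc2ccccc2)cc1 | intermediate
29 | 4β,5β‑epoxide, benzyl‑protected | CC(C)[C@H]1[C@@H]2C[C@@]3(C)O[C@H]3[C@H]2C[C@@](C)(O)C[C@@H]1OC(=O)c1ccc(OCc2ccccc2)cc1 | intermediate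
30 | CNP0245441.1 | CC(C)[C@H]1[C@@H]2C[C@@]3(C)O[C@H]3[C@H]2C[C@@](C)(O)C[C@@H]1OC(=O)c1ccc(O)cc1 | target

**Count and risks**

Total step count: 22. Longest linear sequence: 19 steps (3 or 1 → 8 → 30).

Step 9. The chiral carboxylate pocket may discriminate poorly between the carbene faces with this hindered 1,1‑disubstituted siloxy alkene, and the heating that the Z arm requires leaves no later point at which enantiomeric purity could be raised. Fallback: setting out from 8 and 13, the tandem reaction is run with achiral Rh2(O2CCMe3)4 (dirhodium tetrapivalate). This gives 14 together with the mirror‑image cyclopropane F1 and, after the thermal shift, 15 together with the mirror‑image cycloheptadiene F2. Reduction as in step 10 gives 16 together with the mirror‑image allylic alcohol F3. Epoxidation as in step 11 then acts as a resolution, because the tartrate reagent adds oxygen to the same face of the allylic alcohol unit in both enantiomers: 16 becomes 17 and F3 becomes the diastereomeric epoxy alcohol F4, whose epoxide lies trans to the C6 side chain. The diastereomers are separated by chromatography and the route is rejoined at 17, the absolute configuration now coming from the epoxidation reagent instead of the carbene catalyst.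

Step 14. Under basic methanol the tertiary aldol unit (C8 hydroxyl β to the new C10 ketone) may undergo retro‑aldol ring opening or β‑elimination before the slow enolisation toward the hindered C1 has reached equilibrium. Fallback: setting out from 19, the tertiary hydroxyl is first silylated (Et3SiOTf, 2,6‑lutidine, CH2Cl2, −78 °C) to the C8 triethylsilyl ether F5. Methanolysis of the enol ether then gives the C1‑epimeric silyloxy ketone F6, which cannot form an alkoxide at C8 and can therefore be equilibrated with the stronger base NaOMe in methanol to the 1β‑isopropyl silyloxy ketone F7. HF·pyridine buffered with pyridine (THF, 0 °C) should remove the triethylsilyl ether ahead of the primary TBS ether, and the route is rejoined at 21.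

Step 21. Oxygen delivery from the bishomoallylic C8 hydroxyl may be too weak to override attack on the α face, and an α epoxide would be opened by that hydroxyl to a cyclic ether. Fallback: setting out from 28, the C8 hydroxyl is silylated (Et3SiOTf, 2,6‑lutidine) to the triethylsilyl ether F8, so that it shields the β face and can no longer attack C5. N‑Bromosuccinimide in aqueous THF at 0 °C should then form the bromonium ion on the α face, and water opens it at the tertiary C4 from the β face to give the bromohydrin F9 (4β‑OH, 5α‑Br). K2CO3 in methanol closes it with inversion at C5 to the silylated β‑epoxide F10, and Bu4NF in THF removes the silyl ether, rejoining the route at 29.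

Further compounds
F1 | step 9 | mirror‑image cyclopropane (enantiomer of 14) | CCOC(=O)[C@]1(/C=C/CO[Si](C)(C)C(C)(C)C)C[C@@]1(O[Si](C)(C)C(C)(C)C)/C(C(C)C)=C\CC2(C)OCCO2
F2 | step 9 | mirror‑image cycloheptadiene (enantiomer of 15) | CC(C)C1=C(O[Si](C)(C)C(C)(C)C)CC(C(=O)OCC)=C[C@@H](CO[Si](C)(C)C(C)(C)C)[C@@H]1CC2(C)OCCO2
F3 | step 9 | mirror‑image allylic alcohol (enantiomer of 16) | CC(C)C1=C(O[Si](C)(C)C(C)(C)C)CC(CO)=C[C@@H](CO[Si](C)(C)C(C)(C)C)[C@@H]1CC2(C)OCCO2
F4 | step 9 | diastereomeric epoxy alcohol (epoxide trans to the C6 side chain) | CC(C)C1=C(O[Si](C)(C)C(C)(C)C)C[C@]2(CO)O[C@@H]2[C@@H](CO[Si](C)(C)C(C)(C)C)[C@@H]1CC3(C)OCCO3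
F5 | step 14 | C8 triethylsilyl ether of 19 | CC(C)C1=C(O[Si](C)(C)C(C)(C)C)C[C@](C)(O[Si](CC)(CC)CC)C[C@H](CO[Si](C)(C)C(C)(C)C)[C@H]1CC2(C)OCCO2
F6 | step 14 | C1‑epimeric silyloxy ketone (not isolated) | CC(C)[C@@H]1[C@H](CC2(C)OCCO2)[C@@H](CO[Si](C)(C)C(C)(C)C)C[C@@](C)(O[Si](CC)(CC)CC)CC1=O
F7 | step 14 | 1β‑isopropyl silyloxy ketone (C8 triethylsilyl ether of 21) | CC(C)[C@H]1[C@H](CC2(C)OCCO2)[C@@H](CO[Si](C)(C)C(C)(C)C)C[C@@](C)(O[Si](CC)(CC)CC)CC1=O
F8 | step 21 | triethylsilyl ether of 28 | CC(C)[C@H]1[C@@H]2CC(C)=C[C@H]2C[C@@](C)(O[Si](CC)(CC)CC)C[C@@H]1OC(=O)c1ccc(OCc2ccccc2)cc1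
F9 | step 21 | bromohydrin (4β‑OH, 5α‑Br, 8‑O‑triethylsilyl) | CC(C)[C@H]1[C@@H]2C[C@@](C)(O)[C@H](Br)[C@H]2C[C@@](C)(O[Si](CC)(CC)CC)C[C@@H]1OC(=O)c1ccc(OCc2ccccc2)cc1
F10 | step 21 | silylated β‑epoxide (triethylsilyl ether of 29) | CC(C)[C@H]1[C@@H]2C[C@@]3(C)O[C@H]3[C@H]2C[C@@](C)(O[Si](CC)(CC)CC)C[C@@H]1OC(=O)c1ccc(OCc2ccccc2)cc1
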